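**Retrosynthetic overview**

1. The strategy rests on the lactone C(=O)–O unit of the seven-membered 1,4-dioxepinone ring. Its carbonyl sits on a ring A carbon flanked by the CH3-bearing carbon and the ether-oxygen-bearing carbon; its oxygen sits on a ring B carbon flanked by the CH2OAc-bearing carbon and the other ether-oxygen-bearing carbon. This doubly hindered ester is made last of the skeletal bonds, from an aryl iodide, CO and a phenol, so that the aryl–C(=O) and C(=O)–O bonds form in one palladium-catalysed step.
2. The iodo diaryl ether comes from SNAr of a hexasubstituted ring B phenol on 2-fluoro-3-iodo-6-(methoxymethoxy)-4-methylbenzaldehyde (ring A, from 3-fluoro-5-methylphenol by ortho-lithiation/formylation and para-iodination).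
3. Ring B comes from 3,4-dihydroxybenzaldehyde: Baeyer–Villiger oxidation gives the 1,2,4-trioxygenated core and three directed metalations add CH2OH, CO2tBu and CHO. A 1,3-dioxine acetonide ties the later lactone oxygen to the CH2OH, so only the ether-forming phenol is free for the SNAr; the acetate is put on after the ring closure because an ortho-(acetoxymethyl)phenoxide would lose acetate under base.
4. Ring order: diaryl ether link (step 11), dioxepinone ring (step 13), γ-lactol ring on acid deprotection (step 15). The lactol stereocentre is set last by dynamic kinetic O-allyloxycarbonylation (step 16) and uncovered under neutral conditions (step 17).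

Key step: step 13

Remark: a 3-hydroxyphthalide can epimerise by ring opening to the formyl acid; it is assumed that the closed lactol keeps its configuration in cold, neutral to weakly acidic, aprotic media, and that the antipode of the isothiourea that leads to the (R)-carbonate 28 is chosen after a trial with each.

**Route**

Step 1
Reactants: 1 3-fluoro-5-methylphenol
Product: 2 1-fluoro-3-(methoxymethoxy)-5-methylbenzene
Conditions: MOMCl, iPr2NEt, CH2Cl2, 0 °C → rt
Reagents that add atoms: chloromethyl methyl ether COCCl
Why: O-alkylation of the phenol by the α-chloro ether (MOM protection) masks the phenol and installs a strong ortho-directing group.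

Step 2
Reactants: 2 1-fluoro-3-(methoxymethoxy)-5-methylbenzene
Product: 4 2-fluoro-6-(methoxymethoxy)-4-methylbenzaldehyde, via aryllithium 3 (not isolated)
Conditions: nBuLi, THF, −78 °C; DMF, −78 → 0 °C; aq. NH4Cl
Reagents that add atoms: N,N-dimethylformamide CN(C)C=O
Why: Directed ortho-metalation should occur at the CH flanked by OMOM and F (chelation by OMOM plus the inductive effect of F), and formylation of the aryllithium with DMF at −78 °C precedes any loss of LiF.

Step 3
Reactants: 4 2-fluoro-6-(methoxymethoxy)-4-methylbenzaldehyde
Product: 5 2-fluoro-3-iodo-6-(methoxymethoxy)-4-methylbenzaldehyde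
Conditions: NIS, AgN(SO2CF3)2 (5 mol%), CH2Cl2, 0 °C → rt, dark
Reagents that add atoms: N-iodosuccinimide O=C1CCC(=O)N1I
Why: Electrophilic aromatic iodination with silver-activated NIS should go para to the OMOM donor, at the CH flanked by the small F and CH3 and not at the CH next to the bulkier OMOM, both open sites being meta to the formyl group.

Step 4
Reactants: 6 3,4-dihydroxybenzaldehyde
Product: 7 2,2-diphenyl-1,3-benzodioxole-5-carbaldehyde
Conditions: Ph2CCl2, Ph2O, 170 °C
Reagents that add atoms: dichlorodiphenylmethane ClC(Cl)(c1ccccc1)c1ccccc1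
Why: Double substitution of the gem-dichloride by the catechol (ketalisation) ties both catechol oxygens into a diphenylmethylene ketal that tolerates peracid and alkyllithium and is removable by hydrogenolysis.

Step 5
Reactants: 7 2,2-diphenyl-1,3-benzodioxole-5-carbaldehyde
Product: 9 2,2-diphenyl-1,3-benzodioxol-5-ol, via aryl formate 8 (not isolated)
Conditions: mCPBA, CH2Cl2, 0 °C → rt; then K2CO3 (cat.), MeOH, rt
Reagents that add atoms: 3-chloroperoxybenzoic acid O=C(OO)c1cccc(Cl)c1
Why: Baeyer–Villiger oxidation of the electron-rich benzaldehyde proceeds by aryl migration to the aryl formate, which is methanolysed to the phenol.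

Step 6
Reactants: 9 2,2-diphenyl-1,3-benzodioxol-5-ol
Product: 10 5-(methoxymethoxy)-2,2-diphenyl-1,3-benzodioxole
Conditions: MOMCl, iPr2NEt, CH2Cl2, 0 °C → rt
Reagents that add atoms: chloromethyl methyl ether COCCl
Why: MOM protection of the phenol gives the group that directs both later lithiations of ring B and stays until the final acid step.

Step 7
Reactants: 10 5-(methoxymethoxy)-2,2-diphenyl-1,3-benzodioxole
Product: 13 [5-(methoxymethoxy)-2,2-diphenyl-1,3-benzodioxol-4-yl]methanol, via aryllithium 11 (not isolated), via aldehyde 12 (not isolated)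
Conditions: nBuLi, THF, −78 → 0 °C; DMF, −78 °C → rt; then MeOH, NaBH4, 0 °C
Reagents that add atoms: N,N-dimethylformamide CN(C)C=O
Why: Directed ortho-metalation should take place at C4, the CH between OMOM and the dioxole oxygen (cooperative direction as in sesamol ethers), then formylation with DMF and hydride reduction in the same pot give the benzylic alcohol.

Step 8
Reactants: 13 [5-(methoxymethoxy)-2,2-diphenyl-1,3-benzodioxol-4-yl]methanol
Product: 15 5-(methoxymethoxy)-2,2-dimethyl-4H-1,3-benzodioxin-8-ol, via catechol triol 14 (not isolated)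
Conditions: H2 (1 atm), 10% Pd on carbon, EtOAc, rt; filtration under Ar; then Me2C(OMe)2, PPTS (cat.), acetone, rt
Reagents that add atoms: 2,2-dimethoxypropane COC(C)(C)OC
Why: Hydrogenolysis of the diphenylmethylene ketal frees the air-sensitive catechol, and acid-catalysed transketalisation then closes the six-membered 1,3-dioxine on the benzylic alcohol and its only ortho phenol (easier than the strained catechol acetonide), which leaves the other phenol free.

Step 9
Reactants: 15 5-(methoxymethoxy)-2,2-dimethyl-4H-1,3-benzodioxin-8-ol
Product: 17 tert-butyl 8-[(tert-butoxycarbonyl)oxy]-5-(methoxymethoxy)-2,2-dimethyl-4H-1,3-benzodioxine-6-carboxylate, via dilithio species 16 (not isolated)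
Conditions: nBuLi (2.3 equiv), TMEDA, THF, −20 → 0 °C; Boc2O (3.5 equiv), −78 °C → rt
Reagents that add atoms: di-tert-butyl dicarbonate CC(C)(C)OC(=O)OC(=O)OC(C)(C)C
Why: Directed ortho-metalation of the lithium phenoxide should occur ortho to OMOM (meta to the deactivating O–Li), and Boc2O acylates the aryllithium to the tert-butyl ester and caps the phenoxide as its tert-butyl carbonate.

Step 10
Reactants: 17 tert-butyl 8-[(tert-butoxycarbonyl)oxy]-5-(methoxymethoxy)-2,2-dimethyl-4H-1,3-benzodioxine-6-carboxylate
Product: 20 tert-butyl 7-formyl-8-hydroxy-5-(methoxymethoxy)-2,2-dimethyl-4H-1,3-benzodioxine-6-carboxylate, via arylmagnesium chloride 18 (not isolated), via carbonate aldehyde 19 (not isolated)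
Conditions: TMPMgCl·LiCl, THF, 0 °C; DMF, 0 °C → rt; aq. NH4Cl; then K2CO3 (cat.), MeOH, 0 °C
Reagents that add atoms: N,N-dimethylformamide CN(C)C=O
Why: Directed magnesiation by the hindered amide base at the only remaining aromatic CH (flanked by the ester and carbonate directing groups, both tolerated), formylation with DMF and methanolysis of the labile aryl carbonate should give the salicylaldehyde.

Step 11
Reactants: 20 tert-butyl 7-formyl-8-hydroxy-5-(methoxymethoxy)-2,2-dimethyl-4H-1,3-benzodioxine-6-carboxylate, 5 2-fluoro-3-iodo-6-(methoxymethoxy)-4-methylbenzaldehyde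
Product: 21 tert-butyl 7-formyl-8-[2-formyl-6-iodo-3-(methoxymethoxy)-5-methylphenoxy]-5-(methoxymethoxy)-2,2-dimethyl-4H-1,3-benzodioxine-6-carboxylate
Conditions: Cs2CO3, DMF, 70 °C
Reagents that add atoms: none
Why: Nucleophilic aromatic substitution (addition–elimination) of the fluoride ortho to the formyl group by the caesium phenoxide forms the diaryl ether, the unactivated iodide staying untouched in the absence of a transition metal.

Step 12
Reactants: 21 tert-butyl 7-formyl-8-[2-formyl-6-iodo-3-(methoxymethoxy)-5-methylphenoxy]-5-(methoxymethoxy)-2,2-dimethyl-4H-1,3-benzodioxine-6-carboxylate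
Product: 22 tert-butyl 2-formyl-3-[2-formyl-6-iodo-3-(methoxymethoxy)-5-methylphenoxy]-4-hydroxy-5-(hydroxymethyl)-6-(methoxymethoxy)benzoate
Conditions: AcOH–THF–H2O (3:1:1), 45 °C
Reagents that add atoms: none
Why: Mild acid hydrolysis of the isopropylidene ketal (a ketone acetal with a phenol leaving group) is much faster than hydrolysis of the formaldehyde-derived MOM acetals or cleavage of the tert-butyl ester.

Step 13
Reactants: 22 tert-butyl 2-formyl-3-[2-formyl-6-iodo-3-(methoxymethoxy)-5-methylphenoxy]-4-hydroxy-5-(hydroxymethyl)-6-(methoxymethoxy)benzoate, 23 carbon monoxide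
Product: 24 tert-butyl 4,6-diformyl-9-(hydroxymethyl)-3,8-bis(methoxymethoxy)-1-methyl-11-oxo-11H-dibenzo[b,e][1,4]dioxepine-7-carboxylate
Conditions: CO (1 atm), Pd(OAc)2 (10 mol%), Xantphos (12 mol%), Et3N, toluene (0.01 M), 80 °C
Reagents that add atoms: carbon monoxide [C-]#[O+]
Why: Pd(OAc)2 is reduced in situ to zerovalent palladium, which adds oxidatively to the C–I bond of ring A; CO inserts to give an aroyl complex of divalent palladium, and the ring B phenoxide captures the acyl group with release of the lactone and zerovalent palladium. The closest known reaction type is the palladium-catalysed intramolecular alkoxy- or aryloxycarbonylation of aryl iodides bearing a hydroxyl group, which gives benzo-fused lactones. The seven-membered dioxepinone ring closes by 7-exo-trig attack of the phenoxide oxygen on the acyl carbon (equivalently C–O reductive elimination from an eight-membered acyl aryloxo palladacycle), helped by the wide bite angle of Xantphos. No stereocentre is formed. The step needs the phenol to win over the primary benzylic alcohol and carbonylation to win over direct C–O coupling: the alcohol could only close a strained meta-bridged nine-membered ring or react between molecules (held back by the 0.01 M dilution and its lower acidity), and under 1 atm CO insertion into the hindered aryl–palladium bond should outrun reductive elimination to a dibenzodioxin. The hindered aroyl unit is never handled as a free acid, and the formyl groups, MOM ethers and tert-butyl ester are inert here.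

Step 14
Reactants: 24 tert-butyl 4,6-diformyl-9-(hydroxymethyl)-3,8-bis(methoxymethoxy)-1-methyl-11-oxo-11H-dibenzo[b,e][1,4]dioxepine-7-carboxylate
Product: 25 tert-butyl 9-(acetoxymethyl)-4,6-diformyl-3,8-bis(methoxymethoxy)-1-methyl-11-oxo-11H-dibenzo[b,e][1,4]dioxepine-7-carboxylate
Conditions: Ac2O, pyridine, DMAP (cat.), CH2Cl2, 0 °C
Reagents that add atoms: acetic anhydride CC(=O)OC(C)=O
Why: DMAP-catalysed acylation of the only free hydroxyl group, the primary benzylic alcohol, installs the acetate once no free ortho phenol is left to expel it.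

Step 15
Reactants: 25 tert-butyl 9-(acetoxymethyl)-4,6-diformyl-3,8-bis(methoxymethoxy)-1-methyl-11-oxo-11H-dibenzo[b,e][1,4]dioxepine-7-carboxylate
Product: 27 racemic galbinic acid, via formyl acid 26 (not isolated)
Conditions: TFA–CH2Cl2–H2O (10:10:1), 0 °C → rt
Reagents that add atoms: none
Why: Acidolysis removes both MOM acetals and the tert-butyl ester (as isobutene), and the freed acid adds to the neighbouring formyl group (ring–chain tautomerism) to close the 3-hydroxyphthalide lactol, expected as the racemate.

Step 16
Reactants: 27 racemic galbinic acid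
Product: 28 tris(allyl carbonate) of galbinic acid (both phenols and the lactol oxygen carbonated; lactol carbon R)
Conditions: diallyl dicarbonate (4 equiv), HyperBTM ((2S,3R)-3-isopropyl-2-phenyl-3,4-dihydro-2H-benzo[4,5]thiazolo[3,2-a]pyrimidine or its antipode, 10 mol%), iPr2NEt, CH2Cl2, −20 °C
Reagents that add atoms: diallyl dicarbonate C=CCOC(=O)OC(=O)OCC=C
Why: Proposed new method: the chiral isothiourea is acylated by the dicarbonate to an N-allyloxycarbonyl isothiouronium ion that should transfer the carbonate group to one lactol enantiomer faster than to the other while iPr2NEt keeps the two in equilibrium through the ring-opened formyl carboxylate, so the stereocentre is set by the catalyst (dynamic kinetic resolution); the closest known reaction type is the isothiourea-catalysed acylative dynamic kinetic resolution of lactols such as 3-hydroxyphthalides with carboxylic anhydrides, and the two phenols are carbonated as well without consequence because all three carbonates fall in step 17.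

Step 17
Reactants: 28 tris(allyl carbonate) of galbinic acid (lactol carbon R)
Product: 29 galbinic acid (lactol carbon S)
Conditions: Pd(PPh3)4 (5 mol%), PhSiH3, CH2Cl2, 0 °C; cold aq. citric acid work-up
Reagents that add atoms: none
Why: Zerovalent palladium ionises the three allyl–oxygen bonds (Tsuji–Trost-type deallylation), phenylsilane reduces the π-allyl complexes to propene and the carbonic half-esters lose CO2 on work-up, so no bond to the lactol carbon is broken and its configuration should be retained (the descriptor changes from R to S only through the CIP priorities).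

**Compound list**

1 | 3-fluoro-5-methylphenol | Cc1cc(O)cc(F)c1 | starting material
2 | 1-fluoro-3-(methoxymethoxy)-5-methylbenzene | COCOc1cc(C)cc(F)c1 | intermediate
3 | [2-fluoro-6-(methoxymethoxy)-4-methylphenyl]lithium | COCOc1cc(C)cc(F)c1[Li] | intermediate (not isolated)
4 | 2-fluoro-6-(methoxymethoxy)-4-methylbenzaldehyde | COCOc1cc(C)cc(F)c1C=O | intermediate
5 | 2-fluoro-3-iodo-6-(methoxymethoxy)-4-methylbenzaldehyde | COCOc1cc(C)c(I)c(F)c1C=O | intermediate
6 | 3,4-dihydroxybenzaldehyde | O=Cc1ccc(O)c(O)c1 | starting material
7 | 2,2-diphenyl-1,3-benzodioxole-5-carbaldehyde | O=Cc1ccc2OC(c3ccccc3)(c3ccccc3)Oc2c1 | intermediate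
8 | 2,2-diphenyl-1,3-benzodioxol-5-yl formate | O=COc1ccc2OC(c3ccccc3)(c3ccccc3)Oc2c1 | intermediate (not isolated)
9 | 2,2-diphenyl-1,3-benzodioxol-5-ol | Oc1ccc2OC(c3ccccc3)(c3ccccc3)Oc2c1 | intermediate
10 | 5-(methoxymethoxy)-2,2-diphenyl-1,3-benzodioxole | COCOc1ccc2OC(c3ccccc3)(c3ccccc3)Oc2c1 | intermediate
11 | [5-(methoxymethoxy)-2,2-diphenyl-1,3-benzodioxol-4-yl]lithium | COCOc1ccc2OC(c3ccccc3)(c3ccccc3)Oc2c1[Li] | intermediate (not isolated)
12 | 5-(methoxymethoxy)-2,2-diphenyl-1,3-benzodioxole-4-carbaldehyde | COCOc1ccc2OC(c3ccccc3)(c3ccccc3)Oc2c1C=O | intermediate (not isolated)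
13 | [5-(methoxymethoxy)-2,2-diphenyl-1,3-benzodioxol-4-yl]methanol | COCOc1ccc2OC(c3ccccc3)(c3ccccc3)Oc2c1CO | intermediate
14 | 3-(hydroxymethyl)-4-(methoxymethoxy)benzene-1,2-diol | COCOc1ccc(O)c(O)c1CO | intermediate (not isolated)
15 | 5-(methoxymethoxy)-2,2-dimethyl-4H-1,3-benzodioxin-8-ol | COCOc1ccc(O)c2OC(C)(C)OCc12 | intermediate
16 | lithium 6-lithio-5-(methoxymethoxy)-2,2-dimethyl-4H-1,3-benzodioxin-8-olate | COCOc1c([Li])cc(O[Li])c2OC(C)(C)OCc12 | intermediate (not isolated)
17 | tert-butyl 8-[(tert-butoxycarbonyl)oxy]-5-(methoxymethoxy)-2,2-dimethyl-4H-1,3-benzodioxine-6-carboxylate | COCOc1c(C(=O)OC(C)(C)C)cc(OC(=O)OC(C)(C)C)c2OC(C)(C)OCc12 | intermediate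
18 | 7-(chloromagnesio) derivative of 17 | COCOc1c(C(=O)OC(C)(C)C)c([Mg]Cl)c(OC(=O)OC(C)(C)C)c2OC(C)(C)OCc12 | intermediate (not isolated)
19 | tert-butyl 8-[(tert-butoxycarbonyl)oxy]-7-formyl-5-(methoxymethoxy)-2,2-dimethyl-4H-1,3-benzodioxine-6-carboxylate | COCOc1c(C(=O)OC(C)(C)C)c(C=O)c(OC(=O)OC(C)(C)C)c2OC(C)(C)OCc12 | intermediate (not isolated)
20 | tert-butyl 7-formyl-8-hydroxy-5-(methoxymethoxy)-2,2-dimethyl-4H-1,3-benzodioxine-6-carboxylate | COCOc1c(C(=O)OC(C)(C)C)c(C=O)c(O)c2OC(C)(C)OCc12 | intermediate
21 | tert-butyl 7-formyl-8-[2-formyl-6-iodo-3-(methoxymethoxy)-5-methylphenoxy]-5-(methoxymethoxy)-2,2-dimethyl-4H-1,3-benzodioxine-6-carboxylate | COCOc1c(C(=O)OC(C)(C)C)c(C=O)c(Oc3c(C=O)c(OCOC)cc(C)c3I)c2OC(C)(C)OCc12 | intermediate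
22 | tert-butyl 2-formyl-3-[2-formyl-6-iodo-3-(methoxymethoxy)-5-methylphenoxy]-4-hydroxy-5-(hydroxymethyl)-6-(methoxymethoxy)benzoate (key-step precursor) | COCOc1c(CO)c(O)c(Oc2c(C=O)c(OCOC)cc(C)c2I)c(C=O)c1C(=O)OC(C)(C)C | intermediate
23 | carbon monoxide | [C-]#[O+] | starting material
24 | tert-butyl 4,6-diformyl-9-(hydroxymethyl)-3,8-bis(methoxymethoxy)-1-methyl-11-oxo-11H-dibenzo[b,e][1,4]dioxepine-7-carboxylate (key-step product) | OCc1c(OCOC)c(C(=O)OC(C)(C)C)c(C=O)c3c1OC(=O)c1c(C)cc(OCOC)c(C=O)c1O3 | intermediate
25 | tert-butyl 9-(acetoxymethyl)-4,6-diformyl-3,8-bis(methoxymethoxy)-1-methyl-11-oxo-11H-dibenzo[b,e][1,4]dioxepine-7-carboxylate | CC(=O)OCc1c(OCOC)c(C(=O)OC(C)(C)C)c(C=O)c3c1OC(=O)c1c(C)cc(OCOC)c(C=O)c1O3 | intermediate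
26 | 9-(acetoxymethyl)-4,6-diformyl-3,8-dihydroxy-1-methyl-11-oxo-11H-dibenzo[b,e][1,4]dioxepine-7-carboxylic acid | CC(=O)OCc1c(O)c(C(=O)O)c(C=O)c3c1OC(=O)c1c(C)cc(O)c(C=O)c1O3 | intermediate (not isolated)
27 | racemic galbinic acid (lactol carbon unassigned) | CC(=O)OCc1c(O)c2c(c3c1OC(=O)c1c(C)cc(O)c(C=O)c1O3)C(O)OC2=O | intermediate
28 | tris(allyl carbonate) of galbinic acid, allyl carbonates on both phenols and on the lactol oxygen, lactol carbon R | CC(=O)OCc1c(OC(=O)OCC=C)c2c(c3c1OC(=O)c1c(C)cc(OC(=O)OCC=C)c(C=O)c1O3)[C@@H](OC(=O)OCC=C)OC2=O | intermediate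
29 | galbinic acid, lactol carbon S | CC(=O)OCc1c(O)c2c(c3c1OC(=O)c1c(C)cc(O)c(C=O)c1O3)[C@@H](O)OC2=O | target

**Step count and risks**

Total step count: 17 steps. Longest linear sequence: 14 steps (steps 4 to 17, from 3,4-dihydroxybenzaldehyde 6).

Steps most likely to fail:

Step 16 (carries the new-method label). What may go wrong: weak enantiodiscrimination in the carbonate transfer, lactol racemisation that is slower than acylation so that only a kinetic resolution results, or loss of acetate from ring B through an ortho-quinone methide while a phenoxide is present. Fallback with known chemistry: set out from racemic galbinic acid 27 and separate the enantiomers by preparative chromatography on an immobilised polysaccharide chiral stationary phase with a weakly acidified, non-basic eluent at low temperature. The S enantiomer is collected as 29; the R enantiomer is racemised with a trace of amine and recycled. This replaces the catalytic resolution by a physical one, needs neither step 16 nor step 17, and makes no new compound (F0).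

Step 13 (key step). What may go wrong: capture of the hindered aroylpalladium by the hindered phenoxide is slow, so that hydrodeiodination or acylation of the benzylic alcohol of a second molecule takes over. Fallback: set out from 22 and run a palladium-catalysed aryloxycarbonylation with 2,4,6-trichlorophenyl formate as the CO source (Pd(OAc)2, Xantphos, Et3N, toluene), which hands the acyl group to the small, acidic trichlorophenoxide and gives the 2,4,6-trichlorophenyl ester F1. The ring is then closed without metal by transesterification of this active ester with the ring B phenoxide (DBU or Cs2CO3, MeCN, high dilution), which returns to the route at 24.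

Step 11. What may go wrong: slow addition of the chelated salicylaldehyde-type phenoxide, hindered on both sides, to a C–F carbon that is itself flanked by CHO and I, with decomposition on long heating. Fallback: set out from phenol 20 and the iodine-free fluoride 4, whose C–F carbon has only one large neighbour. SNAr (Cs2CO3, DMF) gives the iodine-free diaryl ether F2. Iodination with NIS and AgN(SO2CF3)2 then places iodine para to the OMOM group of ring A, ring B having no free position, and returns to the route at 21.

Further compounds
F0 | step 16 | none | none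
F1 | step 13 | tert-butyl 2-formyl-3-[2-formyl-3-(methoxymethoxy)-5-methyl-6-(2,4,6-trichlorophenoxycarbonyl)phenoxy]-4-hydroxy-5-(hydroxymethyl)-6-(methoxymethoxy)benzoate | COCOc1c(CO)c(O)c(Oc2c(C=O)c(OCOC)cc(C)c2C(=O)Oc3c(Cl)cc(Cl)cc3Cl)c(C=O)c1C(=O)OC(C)(C)C
F2 | step 11 | tert-butyl 7-formyl-8-[2-formyl-3-(methoxymethoxy)-5-methylphenoxy]-5-(methoxymethoxy)-2,2-dimethyl-4H-1,3-benzodioxine-6-carboxylate | COCOc1c(C(=O)OC(C)(C)C)c(C=O)c(Oc3c(C=O)c(OCOC)cc(C)c3)c2OC(C)(C)OCc12
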